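## Structural features

The target is a resveratrol trimer built on an indane: ring B (5,7-dihydroxy) is fused to a cyclopentane whose C1 carries the 4-hydroxyphenyl ring A, whose C2 is bonded to C4′ of a 2,3-dihydrobenzofuran (ring C, with the resorcinol ring D on C3′ and the 4-hydroxyphenyl ring E on C2′), and whose C3 carries the exocyclic carbinol carbon Cα with ring F (C7a lies between C1 and C7 in the numbering used throughout). There are six stereocentres: C1, C2, C3 and Cα are contiguous (1S,2R,3S with the three ring substituents all-trans, Cα S), and C2′ and C3′ are trans (R,R). The two groups of centres are separated by the C2–C4′ aryl bond, so neither can relay its configuration to the other and each needs its own absolute control. Fragile groups are the 4-hydroxybenzylic alcohol at Cα (quinone methide formation), the benzylic C2′–O1′ ether (ionises in acid), the C3–H (epimerisable once Cα is a carbonyl) and the electron-rich resorcinol-type rings (sensitive to oxidants and electrophiles). The real difficulty is the crowded 1,2,3-trisubstituted indane: C3a of ring B is meta to both oxygens, so C3–C3a cannot be made by electrophilic substitution, whereas C7a is ortho and para to them. The key step exploits the array C3a–C3–Cα, which maps onto a 1,2-dihydronaphthalene in which Cα is the ring carbon attached to C3a and C3=Cα is the styrene bond. A 1,2-shift of C3a from Cα to C3 then contracts the ring, sets C3 and leaves Cα at the aldehyde oxidation level.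

## Logic of the disconnections

**35 to 34.** The Cα–H bond is cut, which leaves an aryl ketone. The 4-hydroxybenzylic carbinol would not survive any deprotection, so it is created last; the cut removes one stereocentre and the most labile group. The forward step must draw 1,2-induction from C3 on a free octaphenol.

**34 to 33.** The eight O–CH3 bonds are cut. Methyl ethers are the phenol masks that tolerate organometallic reagents, Lewis acids and trivalent iodine, and one kind of protecting group for all eight phenols keeps the step count down. The demand is that the ketone and the dihydrobenzofuran come through a Lewis-acid demethylation that the carbinol would not survive.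

**33 to 32 to 30 + 31.** The ketone is traced to the carbinol and the Cα–ring F bond is cut. This removes ring F and returns Cα to an aldehyde. The forward steps need no selectivity at Cα, which is oxidised again, but C3 of 30 is epimerisable and must rest in its thermodynamic all-trans arrangement.

**30 to 29 to 27.** The aldehyde is traced to its acetal, then C3–C3a is broken and Cα–C3a restored with a C3=Cα double bond. The six-membered precursor has only two carbocyclic stereocentres and can be closed through the electron-rich C7a. The forward step must engage one unactivated styrene in the presence of five electron-rich arenes and add the iodane anti to the C2 aryl group.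

**27 to 26 to 25.** The alkene is traced to a benzylic alcohol and the C1–C7a bond is cut (Friedel–Crafts). Cutting at the diol level keeps ring B fully nucleophilic, and the gain is an open chain with one defined pair of centres. The forward closure must ionise only the 4-methoxybenzylic hydroxyl, form the six-membered and not the seven-membered ring, and place ring A trans to ring C.

**25 to 24 + 4, and 24 to 23.** The bond between the future Cα and C3a is cut, and the lactol is traced to the lactone. This removes ring B and leaves a trans-disubstituted butyrolactone. The forward addition has to stop after one aryl group, which the lactol guarantees where the lactone would not.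

**23 to 17 + 22.** The C2–C4′ bond is cut (conjugate addition). This is the convergent union of the two stereochemical domains and sets C2. The forward step needs a hindered arylboronic acid to add anti to the C5 aryl group of 22 without racemising 22.

**22 to 20 to 18 + 19.** The lactone C–O bond and then the alkynyl–carbinol bond are cut. Two steps from achiral materials give the enantioenriched acceptor. The demand is catalyst-controlled addition to one face of the aldehyde, then a semihydrogenation that stops at the Z-alkene.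

**17 to 14 to 6 + 11.** The C–B bond is cut, then C2′–C3′ and O1′–C2′ ([4+1] annulation). Both heterocyclic stereocentres come from one step on a small achiral phenol. The demand is absolute control by the sulfide part of 11 and trans selectivity in a quinone methide crowded by bromine.

**6 to 5 to 2 + 4; 2 to 1; 4 to 3; 11 to 9 + 10; 9 to 8 to 7.** Functional-group interchanges and one aryl–carbinol C–C bond lead back to commercial materials. Compound 3, through 4, supplies both ring D and ring B, and 7 supplies the chirality of the sulfide. The forward steps demand a site-selective ether cleavage in 1 and double inversion in the thiolane closure.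

## Other disconnections considered

**Alternative 1:** The cut is placed at the two carbon substituents of ring C, C4′–C2 and C3a′–C3′, which are traced to one aryne insertion. In the forward step fluoride desilylates silyl triflate A2 and triflate is lost. The aryne so released from A2 takes up the enolate of β-keto ester A3. The enolate carbon (future C2) adds at the aryne carbon remote from the flanking methoxy group, the aryl anion at C3a′ closes onto the ketone, and the four-membered alkoxide fragments to keto ester A1.
- In its favour: one reliable step from cheap achiral pieces gives the full ring C substitution pattern with regiocontrol, and installs ring D and an acetate arm for C2.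
- Against it here: no stereocentre and no ring of the target is formed. The C3′ ketone still has to become a CH trans to a C2′ aryl group in the absolute sense, the methyl ether next to the ketone has to be singled out for O1′, and the acetate CH2 has to be built into the congested C1–C2–C3 triad.
- Comparison: mechanistically the aryne insertion is at least the equal of any single step of the chosen route. Structurally it solves a problem the chosen route does not have, since the same ring C pattern is bought in 1. In step economy it is clearly longer after A1.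

**Alternative 2:** The cut is C3a–C4, so ring B is made last from a non-aromatic precursor. In the forward step aqueous KOH opens the pyranone ring of the cyclopentane-fused 2-methyl-4-pyranone A5. In the ring-opened triketone form of A5 the terminal methyl carbon condenses onto the ring carbonyl, and dehydration with enolisation gives the resorcinol A4.
- In its favour: the stereotriad and Cα are set by aliphatic chemistry before ring B exists, so there is no regiochemical or oxidant problem at ring B. Ring B arrives with free hydroxyls, differentiated from the methyl ethers. Cα already carries its configuration as a silyl ether, so no late substrate-controlled reduction is needed; on this point it is better than the chosen plan.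
- Against it here: in the open triketone the silyloxy group on Cα is β to a carbonyl and can be lost by elimination in hot hydroxide, and C1 and C3 are enolisable. A5 is itself a long target. The remaining methyl ethers would then have to be removed in the presence of the Cα carbinol, which a Lewis-acid demethylation does not allow.
- Comparison: the fold is as well founded mechanistically as the ring contraction (equal). The chosen plan is much shorter because ring B is bought, and it has a workable deprotection end game.

**Alternative 3:** The cut is C2′–C3′ and O1′–C2′ at the end of the synthesis. In the forward step Cs2CO3 expels sulfinate from hydroxy sulfone A7, which unmasks the quinone methide of ring C. The ylide formed from sulfonium salt A8 in the same flask adds at C3′, and the phenoxide displaces the sulfide at C2′ to give A6, which is identical with 33.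
- In its favour: it is convergent and intrinsically trans-selective. The acid-labile dihydrobenzofuran never meets the Lewis-acid cyclisation, the iodane or the Grignard steps; on this point it is better than the chosen plan. It arrives at the ketone through which the chosen route also passes.
- Against it here: the two new centres must be set relative to three remote indane centres, so a chiral ylide has to work on a late, precious substrate in which ring C is flanked on both sides, and any mismatch gives diastereomers. One ring C oxygen must be kept differentiated through the whole synthesis, and C3 of A7 is enolisable under the carbonate.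
- Comparison: the chosen route uses the same annulation (step 8) on the small achiral phenol 6, where enantiopurity can be checked and upgraded before the union. Step counts are about equal. The alternative places the stereochemical risk late; the chosen plan places the heterocycle at risk through the acid steps.

Key step: step 17

Assumption: the antipodes of ProPhenol (step 10) and of the thiolane (step 8) are taken to induce the stated sense by analogy with their use in aldehyde alkynylation and ylide epoxidation; if either sense is reversed, the mirror-image ligand or sulfide is used and nothing else changes.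

## Route

Step 1
Reactants: 1 2-bromo-4,6-dimethoxybenzaldehyde
Product: 2 2-bromo-6-hydroxy-4-methoxybenzaldehyde
Conditions: BCl3 (1.1 equiv), CH2Cl2, −78 → 0 °C; H2O
Reagents that add atoms: none
Why: Chelation-directed Lewis-acid ether cleavage: BCl3 bound to the formyl oxygen cleaves only the ortho methoxy group, leaving the para methoxy group and the bromide untouched.

Step 2
Reactants: 3 1-bromo-3,5-dimethoxybenzene
Product: 4 3,5-dimethoxyphenylmagnesium bromide (titrated THF solution, kept under argon)
Conditions: Mg turnings (1.2 equiv), I2 (cat.), THF, 50 °C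
Reagents that add atoms: magnesium, [Mg]
Why: Grignard reagent formation by insertion of magnesium into the aryl C–Br bond; the electron-rich aryl bromide inserts cleanly in warm THF, and the titrated solution (made afresh in the same way when needed) serves steps 3 and 14.

Step 3
Reactants: 2 2-bromo-6-hydroxy-4-methoxybenzaldehyde; 4 3,5-dimethoxyphenylmagnesium bromide
Product: 5 3-bromo-2-[(3,5-dimethoxyphenyl)(hydroxy)methyl]-5-methoxyphenol (racemic)
Conditions: 4 (2.5 equiv), THF, 0 °C → rt; aq. NH4Cl
Reagents that add atoms: none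
Why: Grignard 1,2-addition; the first equivalent deprotonates the phenol and the second adds to the aldehyde, and the racemic carbinol centre is erased when the quinone methide forms in step 8.

Step 4
Reactants: 5 3-bromo-2-[(3,5-dimethoxyphenyl)(hydroxy)methyl]-5-methoxyphenol
Product: 6 3-bromo-2-[(3,5-dimethoxyphenyl)(4-methylbenzenesulfonyl)methyl]-5-methoxyphenol (racemic)
Conditions: sodium 4-methylbenzenesulfinate (1.5 equiv), HCO2H/H2O, rt
Reagents that add atoms: sodium 4-methylbenzenesulfinate, Cc1ccc(S(=O)[O-])cc1.[Na+]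
Why: Acid-promoted SN1 substitution of the ortho-hydroxybenzhydrol through its stabilised cation, with S-alkylation of sulfinate; the sulfone is a bench-stable precursor that releases the quinone methide under mild base.

Step 5
Reactants: 7 (2S,5S)-hexane-2,5-diol
Product: 8 (2S,5S)-hexane-2,5-diyl dimethanesulfonate
Conditions: MsCl (2.4 equiv), Et3N, CH2Cl2, 0 °C
Reagents that add atoms: methanesulfonyl chloride, CS(=O)(=O)Cl
Why: O-Sulfonylation of both secondary alcohols with retention of configuration.

Step 6
Reactants: 8 (2S,5S)-hexane-2,5-diyl dimethanesulfonate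
Product: 9 (2R,5R)-2,5-dimethylthiolane
Conditions: Na2S·9H2O, DMSO, rt
Reagents that add atoms: sodium sulfide, [Na+].[Na+].[S-2]
Why: Double SN2 displacement by sulfide; both centres invert, giving the C2-symmetric trans thiolane.

Step 7
Reactants: 9 (2R,5R)-2,5-dimethylthiolane; 10 (4-methoxyphenyl)methanol
Product: 11 (2R,5R)-1-[(4-methoxyphenyl)methyl]-2,5-dimethylthiolan-1-ium tetrafluoroborate
Conditions: HBF4·OEt2 (1.1 equiv), CH2Cl2, 0 °C → rt
Reagents that add atoms: tetrafluoroboric acid (diethyl ether complex), [H+].F[B-](F)(F)F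
Why: Acid-mediated S-alkylation: the 4-methoxybenzyl cation from 10 is captured by sulfur, and because the thiolane is C2-symmetric sulfur is not stereogenic, so a single salt forms.

Step 8
Reactants: 6 3-bromo-2-[(3,5-dimethoxyphenyl)(4-methylbenzenesulfonyl)methyl]-5-methoxyphenol; 11 (2R,5R)-1-[(4-methoxyphenyl)methyl]-2,5-dimethylthiolan-1-ium tetrafluoroborate
Product: 14 (2R,3R)-4-bromo-3-(3,5-dimethoxyphenyl)-6-methoxy-2-(4-methoxyphenyl)-2,3-dihydro-1-benzofuran, via ortho-quinone methide 12 (not isolated), via sulfonium ylide 13 (not isolated)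
Conditions: 11 (1.3 equiv), Cs2CO3 (3 equiv), MeCN/CH2Cl2, −20 °C → rt
Reagents that add atoms: none
Why: Formal [4+1] annulation of a sulfur ylide with an ortho-quinone methide: carbonate expels sulfinate from 6 and deprotonates 11, the ylide carbon adds to the methide carbon (C3′), and the phenoxide displaces the sulfide at C2′ with inversion (5-exo-tet). The C2-symmetric thiolane fixes the reacting face of the ylide carbon and hence C2′ (R); the addition mode that keeps the two aryl groups apart gives the trans relation and hence C3′ (R).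

Step 9
Reactants: 14 (2R,3R)-4-bromo-3-(3,5-dimethoxyphenyl)-6-methoxy-2-(4-methoxyphenyl)-2,3-dihydro-1-benzofuran
Product: 17 [(2R,3R)-3-(3,5-dimethoxyphenyl)-6-methoxy-2-(4-methoxyphenyl)-2,3-dihydro-1-benzofuran-4-yl]boronic acid, via aryllithium 15 (not isolated), via lithium triisopropoxy arylborate 16 (not isolated)
Conditions: B(OiPr)3 (1.5 equiv), n-BuLi (1.1 equiv), THF/toluene, −78 °C; then 1 M HCl, rt
Reagents that add atoms: triisopropyl borate, CC(C)OB(OC(C)C)OC(C)C; water, O
Why: Bromine–lithium exchange with in situ borate trapping, then hydrolysis; the internal quench keeps the aryllithium from abstracting the C3′ proton, so both stereocentres are untouched.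

Step 10
Reactants: 18 4-methoxybenzaldehyde; 19 methyl prop-2-ynoate
Product: 20 methyl (4R)-4-hydroxy-4-(4-methoxyphenyl)but-2-ynoate
Conditions: (S,S)-ProPhenol (10 mol%), Me2Zn (3 equiv), Ph3PO (20 mol%), toluene, 0 °C; aq. NH4Cl
Reagents that add atoms: none
Why: Enantioselective alkynylation of an aldehyde catalysed by Me2Zn and (S,S)-ProPhenol; the dinuclear zinc alkoxide formed from the two delivers the alkynyl group to one carbonyl face and sets the carbinol (4R, which becomes 5S in the butenolide by a priority change only).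

Step 11
Reactants: 20 methyl (4R)-4-hydroxy-4-(4-methoxyphenyl)but-2-ynoate
Product: 22 (5S)-5-(4-methoxyphenyl)furan-2(5H)-one, via Z-hydroxy enoate 21 (not isolated)
Conditions: H2 (1 atm), Pd/CaCO3–Pb(OAc)2, quinoline, EtOAc, rt; then PPTS (cat.), CH2Cl2, rt
Reagents that add atoms: none
Why: Lindlar semihydrogenation gives the Z-enoate, which lactonises by acyl substitution; the stereocentre is not involved.

Step 12
Reactants: 17 [(2R,3R)-3-(3,5-dimethoxyphenyl)-6-methoxy-2-(4-methoxyphenyl)-2,3-dihydro-1-benzofuran-4-yl]boronic acid; 22 (5S)-5-(4-methoxyphenyl)furan-2(5H)-one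
Product: 23 (4R,5S)-4-[(2R,3R)-3-(3,5-dimethoxyphenyl)-6-methoxy-2-(4-methoxyphenyl)-2,3-dihydro-1-benzofuran-4-yl]-5-(4-methoxyphenyl)oxolan-2-one
Conditions: 22 (2.5 equiv), [Rh(OH)((R)-BINAP)]2 (3 mol%), dioxane/H2O (10:1), 40 °C
Reagents that add atoms: none
Why: Hayashi–Miyaura rhodium-catalysed conjugate addition: the aryl–rhodium species inserts the butenolide on the face anti to the C5 aryl group, and (R)-BINAP selects the same face (matched pair), giving the trans lactone and setting future C2. The base-free catalyst [Rh(OH)((R)-BINAP)]2 and the excess of acceptor limit racemisation of 22 and protodeboronation of 17.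

Step 13
Reactants: 23 (4R,5S)-4-[(2R,3R)-3-(3,5-dimethoxyphenyl)-6-methoxy-2-(4-methoxyphenyl)-2,3-dihydro-1-benzofuran-4-yl]-5-(4-methoxyphenyl)oxolan-2-one
Product: 24 (4R,5S)-4-[(2R,3R)-3-(3,5-dimethoxyphenyl)-6-methoxy-2-(4-methoxyphenyl)-2,3-dihydro-1-benzofuran-4-yl]-5-(4-methoxyphenyl)oxolan-2-ol (anomers)
Conditions: iBu2AlH (1.2 equiv), CH2Cl2, −78 °C; aq. KNaC4H4O6
Reagents that add atoms: none
Why: Partial reduction of the lactone to the lactol; the aluminium hemiacetal is stable at −78 °C and collapses only on work-up.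

Step 14
Reactants: 24 (4R,5S)-4-[(2R,3R)-3-(3,5-dimethoxyphenyl)-6-methoxy-2-(4-methoxyphenyl)-2,3-dihydro-1-benzofuran-4-yl]-5-(4-methoxyphenyl)oxolan-2-ol; 4 3,5-dimethoxyphenylmagnesium bromide
Product: 25 (3R,4S)-1-(3,5-dimethoxyphenyl)-3-[(2R,3R)-3-(3,5-dimethoxyphenyl)-6-methoxy-2-(4-methoxyphenyl)-2,3-dihydro-1-benzofuran-4-yl]-4-(4-methoxyphenyl)butane-1,4-diol (C1 epimers)
Conditions: 4 (3 equiv), THF, 0 °C → rt; aq. NH4Cl
Reagents that add atoms: none
Why: Grignard addition to the open hydroxy-aldehyde form of the lactol after deprotonation by the first equivalent; no over-addition is possible, and the new carbinol (an epimer mixture) is removed in step 16.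

Step 15
Reactants: 25 (3R,4S)-1-(3,5-dimethoxyphenyl)-3-[(2R,3R)-3-(3,5-dimethoxyphenyl)-6-methoxy-2-(4-methoxyphenyl)-2,3-dihydro-1-benzofuran-4-yl]-4-(4-methoxyphenyl)butane-1,4-diol
Product: 26 (3S,4S)-3-[(2R,3R)-3-(3,5-dimethoxyphenyl)-6-methoxy-2-(4-methoxyphenyl)-2,3-dihydro-1-benzofuran-4-yl]-5,7-dimethoxy-4-(4-methoxyphenyl)-1,2,3,4-tetrahydronaphthalen-1-ol (C1 epimers)
Conditions: Bi(OTf)3 (5 mol%), CH2Cl2, 0 °C
Reagents that add atoms: none
Why: Intramolecular Friedel–Crafts alkylation (cyclodehydration of the aryltetralin type): only the 4-methoxybenzylic alcohol ionises, and ring B attacks through a carbon ortho and para to its methoxy groups (six-membered closure; both ortho positions are equivalent). The aryl groups end trans-diequatorial, which sets C1; the other hydroxyl sits on a non-stabilised benzylic carbon and stays, and any cyclic ether formed from it re-ionises to the same cation.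

Step 16
Reactants: 26 (3S,4S)-3-[(2R,3R)-3-(3,5-dimethoxyphenyl)-6-methoxy-2-(4-methoxyphenyl)-2,3-dihydro-1-benzofuran-4-yl]-5,7-dimethoxy-4-(4-methoxyphenyl)-1,2,3,4-tetrahydronaphthalen-1-ol
Product: 27 (1S,2S)-2-[(2R,3R)-3-(3,5-dimethoxyphenyl)-6-methoxy-2-(4-methoxyphenyl)-2,3-dihydro-1-benzofuran-4-yl]-6,8-dimethoxy-1-(4-methoxyphenyl)-1,2-dihydronaphthalene
Conditions: MeO2CN(−)SO2N(+)Et3 (1.5 equiv), toluene, 60 °C
Reagents that add atoms: none
Why: Burgess dehydration (syn elimination of the sulfamate) under non-acidic conditions; the only β-hydrogens are on the CH2, so only the styrene forms and both epimers converge.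

Step 17
Reactants: 27 (1S,2S)-2-[(2R,3R)-3-(3,5-dimethoxyphenyl)-6-methoxy-2-(4-methoxyphenyl)-2,3-dihydro-1-benzofuran-4-yl]-6,8-dimethoxy-1-(4-methoxyphenyl)-1,2-dihydronaphthalene
Product: 29 (1S,2R,3S)-3-(dimethoxymethyl)-2-[(2R,3R)-3-(3,5-dimethoxyphenyl)-6-methoxy-2-(4-methoxyphenyl)-2,3-dihydro-1-benzofuran-4-yl]-5,7-dimethoxy-1-(4-methoxyphenyl)indane, via methoxy iodonium tosylate 28 (not isolated)
Conditions: PhI(OH)OTs (1.2 equiv), MeOH/HC(OMe)3 (4:1), 0 °C → rt
Reagents that add atoms: methanol, CO
Why: This is the oxidative ring contraction of a 1,2-dihydronaphthalene by trivalent iodine, the known route to trans-substituted indan-1-yl dimethyl acetals (trivalent thallium as Tl(NO3)3 does the same). The electrophilic iodane adds to the styrene at C3, which leaves the positive charge benzylic at Cα, and methanol caps Cα anti to iodine to give adduct 28. In the all-equatorial half-chair of 28 the C3–I bond is antiperiplanar to the Cα–C3a ring bond, so C3a shifts from Cα to C3 as iodobenzene leaves; the methoxy group on Cα turns the migration origin into an oxocarbenium ion, which methanol traps as the acetal. The five-membered ring is thus closed by a 1,2-aryl (Wagner–Meerwein) shift through a bridged phenonium-like transition state, a contraction of the six-membered ring with C3–C3a as the only new skeletal bond. The new stereocentre C3 is controlled by the C2 aryl group: iodine enters anti to it and the migration inverts C3, placing the acetal carbon trans to ring C, while C1 and C2 are untouched. The step needs chemoselectivity for the alkene over five electron-rich arenes (methanol as a nucleophilic, weakly ionising solvent, low temperature, near-stoichiometric oxidant), Markovnikov regiochemistry (benzylic Cα), and migration of C3a in preference to C1, which the oxocarbenium-forming methoxy group enforces.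

Step 18
Reactants: 29 (1S,2R,3S)-3-(dimethoxymethyl)-2-[(2R,3R)-3-(3,5-dimethoxyphenyl)-6-methoxy-2-(4-methoxyphenyl)-2,3-dihydro-1-benzofuran-4-yl]-5,7-dimethoxy-1-(4-methoxyphenyl)indane
Product: 30 (1S,2R,3S)-2-[(2R,3R)-3-(3,5-dimethoxyphenyl)-6-methoxy-2-(4-methoxyphenyl)-2,3-dihydro-1-benzofuran-4-yl]-5,7-dimethoxy-1-(4-methoxyphenyl)indane-3-carbaldehyde
Conditions: 1 M HCl, THF, rt; then DBU (0.2 equiv), CH2Cl2, rt
Reagents that add atoms: water, O
Why: Acetal hydrolysis; the brief amidine-base treatment equilibrates the benzylic α-centre, so any cis aldehyde converges on the all-trans isomer.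

Step 19
Reactants: 30 (1S,2R,3S)-2-[(2R,3R)-3-(3,5-dimethoxyphenyl)-6-methoxy-2-(4-methoxyphenyl)-2,3-dihydro-1-benzofuran-4-yl]-5,7-dimethoxy-1-(4-methoxyphenyl)indane-3-carbaldehyde; 31 4-methoxyphenylmagnesium bromide
Product: 32 [(1S,2R,3S)-2-[(2R,3R)-3-(3,5-dimethoxyphenyl)-6-methoxy-2-(4-methoxyphenyl)-2,3-dihydro-1-benzofuran-4-yl]-5,7-dimethoxy-1-(4-methoxyphenyl)indan-3-yl](4-methoxyphenyl)methanol (Cα epimers)
Conditions: 31 (1.5 equiv), THF, −78 → 0 °C; aq. NH4Cl
Reagents that add atoms: none
Why: Grignard 1,2-addition; Felkin–Anh delivery of the aryl group should favour the Cα epimer opposite to the target, which is why the centre is reset through the ketone.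

Step 20
Reactants: 32 [(1S,2R,3S)-2-[(2R,3R)-3-(3,5-dimethoxyphenyl)-6-methoxy-2-(4-methoxyphenyl)-2,3-dihydro-1-benzofuran-4-yl]-5,7-dimethoxy-1-(4-methoxyphenyl)indan-3-yl](4-methoxyphenyl)methanol
Product: 33 [(1S,2R,3S)-2-[(2R,3R)-3-(3,5-dimethoxyphenyl)-6-methoxy-2-(4-methoxyphenyl)-2,3-dihydro-1-benzofuran-4-yl]-5,7-dimethoxy-1-(4-methoxyphenyl)indan-3-yl](4-methoxyphenyl)methanone
Conditions: Dess–Martin periodinane (1.5 equiv), NaHCO3, CH2Cl2, rt
Reagents that add atoms: none
Why: Dess–Martin oxidation under buffered neutral conditions; both epimers converge, and the trans ketone is the thermodynamic isomer at C3.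

Step 21
Reactants: 33 [(1S,2R,3S)-2-[(2R,3R)-3-(3,5-dimethoxyphenyl)-6-methoxy-2-(4-methoxyphenyl)-2,3-dihydro-1-benzofuran-4-yl]-5,7-dimethoxy-1-(4-methoxyphenyl)indan-3-yl](4-methoxyphenyl)methanone
Product: 34 [(1S,2R,3S)-2-[(2R,3R)-3-(3,5-dihydroxyphenyl)-6-hydroxy-2-(4-hydroxyphenyl)-2,3-dihydro-1-benzofuran-4-yl]-5,7-dihydroxy-1-(4-hydroxyphenyl)indan-3-yl](4-hydroxyphenyl)methanone
Conditions: BBr3 (20 equiv), CH2Cl2, −78 °C → rt; MeOH then H2O
Reagents that add atoms: none
Why: Lewis-acid cleavage of the eight aryl methyl ethers; the ketone does not ionise as a carbinol would, and the 2,3-trans dihydrobenzofuran is the thermodynamic isomer should C2′–O open reversibly.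

Step 22
Reactants: 34 [(1S,2R,3S)-2-[(2R,3R)-3-(3,5-dihydroxyphenyl)-6-hydroxy-2-(4-hydroxyphenyl)-2,3-dihydro-1-benzofuran-4-yl]-5,7-dihydroxy-1-(4-hydroxyphenyl)indan-3-yl](4-hydroxyphenyl)methanone
Product: 35 (1S,2R,3S)-2-[(2R,3R)-3-(3,5-dihydroxyphenyl)-6-hydroxy-2-(4-hydroxyphenyl)-2,3-dihydro-1-benzofuran-4-yl]-3-[(S)-hydroxy(4-hydroxyphenyl)methyl]-1-(4-hydroxyphenyl)indane-5,7-diol
Conditions: NaBH4 (excess), MeOH, −20 → 0 °C; pH 7 buffer
Reagents that add atoms: none
Why: Felkin–Anh controlled hydride addition to the aryl ketone: with the ring B carbon C3a anti to the incoming hydride and the C3 hydrogen on the side of the ketone aryl group, hydride should enter the Re face and give the S carbinol. Borohydride in methanol tolerates the free phenols, and the neutral work-up protects the 4-hydroxybenzylic alcohol.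

## Compound list

1 | 2-bromo-4,6-dimethoxybenzaldehyde | O=Cc1c(Br)cc(OC)cc1OC | starting material
2 | 2-bromo-6-hydroxy-4-methoxybenzaldehyde | O=Cc1c(Br)cc(OC)cc1O | intermediate
3 | 1-bromo-3,5-dimethoxybenzene | COc1cc(Br)cc(OC)c1 | starting material
4 | 3,5-dimethoxyphenylmagnesium bromide (titrated THF solution) | COc1cc([Mg]Br)cc(OC)c1 | intermediate
5 | 3-bromo-2-[(3,5-dimethoxyphenyl)(hydroxy)methyl]-5-methoxyphenol (racemic) | Oc1cc(OC)cc(Br)c1C(O)c1cc(OC)cc(OC)c1 | intermediate
6 | 3-bromo-2-[(3,5-dimethoxyphenyl)(4-methylbenzenesulfonyl)methyl]-5-methoxyphenol (racemic) | Oc1cc(OC)cc(Br)c1C(c1cc(OC)cc(OC)c1)S(=O)(=O)c1ccc(C)cc1 | intermediate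
7 | (2S,5S)-hexane-2,5-diol | C[C@H](O)CC[C@H](C)O | starting material
8 | (2S,5S)-hexane-2,5-diyl dimethanesulfonate | C[C@H](OS(C)(=O)=O)CC[C@H](C)OS(C)(=O)=O | intermediate
9 | (2R,5R)-2,5-dimethylthiolane | C[C@@H]1CC[C@@H](C)S1 | intermediate
10 | (4-methoxyphenyl)methanol | COc1ccc(CO)cc1 | starting material
11 | (2R,5R)-1-[(4-methoxyphenyl)methyl]-2,5-dimethylthiolan-1-ium tetrafluoroborate | COc1ccc(C[S+]2[C@H](C)CC[C@H]2C)cc1.F[B-](F)(F)F | intermediate
12 | 5-bromo-6-[(3,5-dimethoxyphenyl)methylidene]-3-methoxycyclohexa-2,4-dien-1-one (ortho-quinone methide) | O=C1C=C(OC)C=C(Br)C1=Cc1cc(OC)cc(OC)c1 | intermediate (not isolated)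
13 | (2R,5R)-2,5-dimethylthiolan-1-ium-1-yl (4-methoxyphenyl)methanide (sulfonium ylide) | COc1ccc([CH-][S+]2[C@H](C)CC[C@H]2C)cc1 | intermediate (not isolated)
14 | (2R,3R)-4-bromo-3-(3,5-dimethoxyphenyl)-6-methoxy-2-(4-methoxyphenyl)-2,3-dihydro-1-benzofuran | Brc1cc(OC)cc2c1[C@@H](c1cc(OC)cc(OC)c1)[C@H](c1ccc(OC)cc1)O2 | intermediate
15 | [(2R,3R)-3-(3,5-dimethoxyphenyl)-6-methoxy-2-(4-methoxyphenyl)-2,3-dihydro-1-benzofuran-4-yl]lithium | [Li]c1cc(OC)cc2c1[C@@H](c1cc(OC)cc(OC)c1)[C@H](c1ccc(OC)cc1)O2 | intermediate (not isolated)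
16 | lithium [(2R,3R)-3-(3,5-dimethoxyphenyl)-6-methoxy-2-(4-methoxyphenyl)-2,3-dihydro-1-benzofuran-4-yl]tri(propan-2-yloxy)borate | [Li+].CC(C)O[B-](OC(C)C)(OC(C)C)c1cc(OC)cc2c1[C@@H](c1cc(OC)cc(OC)c1)[C@H](c1ccc(OC)cc1)O2 | intermediate (not isolated)
17 | [(2R,3R)-3-(3,5-dimethoxyphenyl)-6-methoxy-2-(4-methoxyphenyl)-2,3-dihydro-1-benzofuran-4-yl]boronic acid | OB(O)c1cc(OC)cc2c1[C@@H](c1cc(OC)cc(OC)c1)[C@H](c1ccc(OC)cc1)O2 | intermediate
18 | 4-methoxybenzaldehyde | COc1ccc(C=O)cc1 | starting material
19 | methyl prop-2-ynoate | C#CC(=O)OC | starting material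
20 | methyl (4R)-4-hydroxy-4-(4-methoxyphenyl)but-2-ynoate | COC(=O)C#C[C@H](O)c1ccc(OC)cc1 | intermediate
21 | methyl (2Z,4S)-4-hydroxy-4-(4-methoxyphenyl)but-2-enoate | COC(=O)/C=C\[C@H](O)c1ccc(OC)cc1 | intermediate (not isolated)
22 | (5S)-5-(4-methoxyphenyl)furan-2(5H)-one | O=C1C=C[C@@H](c2ccc(OC)cc2)O1 | intermediate
23 | (4R,5S)-4-[(2R,3R)-3-(3,5-dimethoxyphenyl)-6-methoxy-2-(4-methoxyphenyl)-2,3-dihydro-1-benzofuran-4-yl]-5-(4-methoxyphenyl)oxolan-2-one | O=C1C[C@@H]([C@@H](c2ccc(OC)cc2)O1)c1cc(OC)cc2c1[C@@H](c1cc(OC)cc(OC)c1)[C@H](c1ccc(OC)cc1)O2 | intermediate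
24 | (4R,5S)-4-[(2R,3R)-3-(3,5-dimethoxyphenyl)-6-methoxy-2-(4-methoxyphenyl)-2,3-dihydro-1-benzofuran-4-yl]-5-(4-methoxyphenyl)oxolan-2-ol (anomers) | OC1C[C@@H]([C@@H](c2ccc(OC)cc2)O1)c1cc(OC)cc2c1[C@@H](c1cc(OC)cc(OC)c1)[C@H](c1ccc(OC)cc1)O2 | intermediate
25 | (3R,4S)-1-(3,5-dimethoxyphenyl)-3-[(2R,3R)-3-(3,5-dimethoxyphenyl)-6-methoxy-2-(4-methoxyphenyl)-2,3-dihydro-1-benzofuran-4-yl]-4-(4-methoxyphenyl)butane-1,4-diol (C1 epimers) | OC(C[C@@H]([C@H](O)c1ccc(OC)cc1)c1cc(OC)cc2c1[C@@H](c1cc(OC)cc(OC)c1)[C@H](c1ccc(OC)cc1)O2)c1cc(OC)cc(OC)c1 | intermediate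
26 | (3S,4S)-3-[(2R,3R)-3-(3,5-dimethoxyphenyl)-6-methoxy-2-(4-methoxyphenyl)-2,3-dihydro-1-benzofuran-4-yl]-5,7-dimethoxy-4-(4-methoxyphenyl)-1,2,3,4-tetrahydronaphthalen-1-ol (C1 epimers) | COc1ccc([C@H]2c3c(OC)cc(OC)cc3C(O)C[C@@H]2c2cc(OC)cc3c2[C@@H](c2cc(OC)cc(OC)c2)[C@H](c2ccc(OC)cc2)O3)cc1 | intermediate
27 | (1S,2S)-2-[(2R,3R)-3-(3,5-dimethoxyphenyl)-6-methoxy-2-(4-methoxyphenyl)-2,3-dihydro-1-benzofuran-4-yl]-6,8-dimethoxy-1-(4-methoxyphenyl)-1,2-dihydronaphthalene | COc1ccc([C@H]2c3c(OC)cc(OC)cc3C=C[C@@H]2c2cc(OC)cc3c2[C@@H](c2cc(OC)cc(OC)c2)[C@H](c2ccc(OC)cc2)O3)cc1 | intermediate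
28 | phenyl(tetralin-3-yl)iodonium tosylate of 27: iodine on C3 anti to the C2 aryl group, methoxy on C4 trans to iodine, C1 and C2 as in 27 | COc1ccc([C@H]2c3c(OC)cc(OC)cc3[C@H](OC)[C@@H]([I+]c3ccccc3)[C@@H]2c2cc(OC)cc3c2[C@@H](c2cc(OC)cc(OC)c2)[C@H](c2ccc(OC)cc2)O3)cc1.Cc1ccc(S(=O)(=O)[O-])cc1 | intermediate (not isolated)
29 | (1S,2R,3S)-3-(dimethoxymethyl)-2-[(2R,3R)-3-(3,5-dimethoxyphenyl)-6-methoxy-2-(4-methoxyphenyl)-2,3-dihydro-1-benzofuran-4-yl]-5,7-dimethoxy-1-(4-methoxyphenyl)indane | COc1ccc([C@H]2c3c(OC)cc(OC)cc3[C@@H](C(OC)OC)[C@@H]2c2cc(OC)cc3c2[C@@H](c2cc(OC)cc(OC)c2)[C@H](c2ccc(OC)cc2)O3)cc1 | intermediate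
30 | (1S,2R,3S)-2-[(2R,3R)-3-(3,5-dimethoxyphenyl)-6-methoxy-2-(4-methoxyphenyl)-2,3-dihydro-1-benzofuran-4-yl]-5,7-dimethoxy-1-(4-methoxyphenyl)indane-3-carbaldehyde | COc1ccc([C@H]2c3c(OC)cc(OC)cc3[C@@H](C=O)[C@@H]2c2cc(OC)cc3c2[C@@H](c2cc(OC)cc(OC)c2)[C@H](c2ccc(OC)cc2)O3)cc1 | intermediate
31 | 4-methoxyphenylmagnesium bromide (THF solution) | COc1ccc([Mg]Br)cc1 | starting material
32 | [(1S,2R,3S)-2-[(2R,3R)-3-(3,5-dimethoxyphenyl)-6-methoxy-2-(4-methoxyphenyl)-2,3-dihydro-1-benzofuran-4-yl]-5,7-dimethoxy-1-(4-methoxyphenyl)indan-3-yl](4-methoxyphenyl)methanol (Cα epimers) | COc1ccc([C@H]2c3c(OC)cc(OC)cc3[C@@H](C(O)c3ccc(OC)cc3)[C@@H]2c2cc(OC)cc3c2[C@@H](c2cc(OC)cc(OC)c2)[C@H](c2ccc(OC)cc2)O3)cc1 | intermediate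
33 | [(1S,2R,3S)-2-[(2R,3R)-3-(3,5-dimethoxyphenyl)-6-methoxy-2-(4-methoxyphenyl)-2,3-dihydro-1-benzofuran-4-yl]-5,7-dimethoxy-1-(4-methoxyphenyl)indan-3-yl](4-methoxyphenyl)methanone | COc1ccc([C@H]2c3c(OC)cc(OC)cc3[C@@H](C(=O)c3ccc(OC)cc3)[C@@H]2c2cc(OC)cc3c2[C@@H](c2cc(OC)cc(OC)c2)[C@H](c2ccc(OC)cc2)O3)cc1 | intermediate
34 | [(1S,2R,3S)-2-[(2R,3R)-3-(3,5-dihydroxyphenyl)-6-hydroxy-2-(4-hydroxyphenyl)-2,3-dihydro-1-benzofuran-4-yl]-5,7-dihydroxy-1-(4-hydroxyphenyl)indan-3-yl](4-hydroxyphenyl)methanone | Oc1ccc([C@H]2c3c(O)cc(O)cc3[C@@H](C(=O)c3ccc(O)cc3)[C@@H]2c2cc(O)cc3c2[C@@H](c2cc(O)cc(O)c2)[C@H](c2ccc(O)cc2)O3)cc1 | intermediate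
35 | (1S,2R,3S)-2-[(2R,3R)-3-(3,5-dihydroxyphenyl)-6-hydroxy-2-(4-hydroxyphenyl)-2,3-dihydro-1-benzofuran-4-yl]-3-[(S)-hydroxy(4-hydroxyphenyl)methyl]-1-(4-hydroxyphenyl)indane-5,7-diol | Oc1ccc([C@H]2c3c(O)cc(O)cc3[C@@H]([C@H](O)c3ccc(O)cc3)[C@@H]2c2cc(O)cc3c2[C@@H](c2cc(O)cc(O)c2)[C@H](c2ccc(O)cc2)O3)cc1 | target

## Step count and least certain steps

Total: 22 steps. Longest linear sequence: 16 steps (steps 1, 3, 4, 8, 9 and 12 to 22, from 1; the branches from 3 through step 2 and from 7 through steps 5 to 7 are equally long).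

**Step 17 (key step).** The most likely failure is that the trivalent iodine reagent attacks the electron-rich rings (arylation at iodine or one-electron oxidation, ring D first). It may also stop at 1,2-dimethoxylation or dehydrogenate to the naphthalene. The cause is that both methoxy groups of ring B are meta to C3a, so neither the styrene nor the migrating carbon is activated.
Fallback: from 27, epoxidation with dimethyldioxirane (acetone, 0 °C) on the face anti to ring C gives the epoxide F1. Camphorsulfonic acid-catalysed methanolysis opens it at the benzylic carbon with inversion to the trans methoxy alcohol F2. Triflation (Tf2O, 2,6-di-tert-butylpyridine, CH2Cl2, −78 °C) gives the triflate F3, which has the same leaving-group and methoxy arrangement as 28. Warming it in buffered methanol triggers the same 1,2-shift of C3a without an oxidant present, and the route is rejoined at 29.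

**Step 8.** The thiolane may control the ylide face incompletely, eroding enantiopurity. The phenoxide may also be benzylated on oxygen by the sulfonium salt, and the quinone methide, crowded by the neighbouring bromine, may lose trans selectivity.
Fallback: from 6, the same annulation with the achiral 1-[(4-methoxyphenyl)methyl]thiolan-1-ium tetrafluoroborate F4 gives 14 together with its (2S,3S) enantiomer F5. Resolution by preparative chromatography on a chiral stationary phase returns the route at 14.

**Step 12.** The ortho-substituted aryl–rhodium species may insert slowly, so that protodeboronation consumes 17, and traces of base may racemise 22.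
Fallback: from 14, bromine–lithium exchange (15) and transmetalation with MgBr2·OEt2 give the aryl Grignard reagent F6. Copper-mediated conjugate addition (CuBr·SMe2, THF, −78 → −40 °C) to 22 is controlled by the C5 aryl group alone and rejoins the route at 23, bypassing 17.

**Step 15.** The cation may be captured by the second hydroxyl as a 2,5-diaryltetrahydrofuran that needs stronger acid to reopen. Under stronger acid the dihydrobenzofuran C2′–O bond and the second benzylic alcohol begin to ionise. A seven-membered closure onto ring D is the other competitor.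
Fallback: from 23, 3,5-dimethoxyphenyllithium F7 (from 3 and n-BuLi, −78 °C) opens the lactone to the γ-hydroxy ketone F8, which has no second hydroxyl. The same acid cyclisation then gives the tetralone F9, and NaBH4 reduction rejoins the route at 26.

**Step 22.** Facial selectivity may be low, because the two ring substituents on C3 (C2 and C3a) differ little in effective size and substrate control rests on the Felkin–Anh preference alone.
Fallback: from 34, catalyst-controlled asymmetric transfer hydrogenation with RuCl[(S,S)-TsDPEN](p-cymene) and HCO2H/Et3N, which reads aryl against alkyl and not the C3 environment, gives 35 directly; no new compound is made (F0).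

## Further compounds

F1 | step 17 | epoxide of 27 across C3–C4, oxygen anti to the C2 aryl group | COc1ccc([C@H]2c3c(OC)cc(OC)cc3[C@H]4O[C@H]4[C@@H]2c2cc(OC)cc3c2[C@@H](c2cc(OC)cc(OC)c2)[C@H](c2ccc(OC)cc2)O3)cc1
F2 | step 17 | 3-hydroxy-4-methoxy tetralin from F1, hydroxyl anti to the C2 aryl group, methoxy trans to hydroxyl | COc1ccc([C@H]2c3c(OC)cc(OC)cc3[C@H](OC)[C@@H](O)[C@@H]2c2cc(OC)cc3c2[C@@H](c2cc(OC)cc(OC)c2)[C@H](c2ccc(OC)cc2)O3)cc1
F3 | step 17 | trifluoromethanesulfonate of F2 | COc1ccc([C@H]2c3c(OC)cc(OC)cc3[C@H](OC)[C@@H](OS(=O)(=O)C(F)(F)F)[C@@H]2c2cc(OC)cc3c2[C@@H](c2cc(OC)cc(OC)c2)[C@H](c2ccc(OC)cc2)O3)cc1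
F4 | step 8 | 1-[(4-methoxyphenyl)methyl]thiolan-1-ium tetrafluoroborate | COc1ccc(C[S+]2CCCC2)cc1.F[B-](F)(F)F
F5 | step 8 | (2S,3S)-4-bromo-3-(3,5-dimethoxyphenyl)-6-methoxy-2-(4-methoxyphenyl)-2,3-dihydro-1-benzofuran | Brc1cc(OC)cc2c1[C@H](c1cc(OC)cc(OC)c1)[C@@H](c1ccc(OC)cc1)O2
F6 | step 12 | [(2R,3R)-3-(3,5-dimethoxyphenyl)-6-methoxy-2-(4-methoxyphenyl)-2,3-dihydro-1-benzofuran-4-yl]magnesium bromide | Br[Mg]c1cc(OC)cc2c1[C@@H](c1cc(OC)cc(OC)c1)[C@H](c1ccc(OC)cc1)O2
F7 | step 15 | 3,5-dimethoxyphenyllithium | [Li]c1cc(OC)cc(OC)c1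
F8 | step 15 | (3R,4S)-1-(3,5-dimethoxyphenyl)-3-[(2R,3R)-3-(3,5-dimethoxyphenyl)-6-methoxy-2-(4-methoxyphenyl)-2,3-dihydro-1-benzofuran-4-yl]-4-hydroxy-4-(4-methoxyphenyl)butan-1-one | O=C(C[C@@H]([C@H](O)c1ccc(OC)cc1)c1cc(OC)cc2c1[C@@H](c1cc(OC)cc(OC)c1)[C@H](c1ccc(OC)cc1)O2)c1cc(OC)cc(OC)c1
F9 | step 15 | (3S,4S)-3-[(2R,3R)-3-(3,5-dimethoxyphenyl)-6-methoxy-2-(4-methoxyphenyl)-2,3-dihydro-1-benzofuran-4-yl]-5,7-dimethoxy-4-(4-methoxyphenyl)-3,4-dihydronaphthalen-1(2H)-one | COc1ccc([C@H]2c3c(OC)cc(OC)cc3C(=O)C[C@@H]2c2cc(OC)cc3c2[C@@H](c2cc(OC)cc(OC)c2)[C@H](c2ccc(OC)cc2)O3)cc1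
F0 | step 22 | none | none
A1 | alternative 1 | methyl 2-[2-(3,5-dimethoxybenzoyl)-3,5-dimethoxyphenyl]acetate | COC(=O)Cc1cc(OC)cc(OC)c1C(=O)c1cc(OC)cc(OC)c1
A2 | alternative 1 | 3,5-dimethoxy-2-(trimethylsilyl)phenyl trifluoromethanesulfonate | COc1cc(OC)c([Si](C)(C)C)c(OS(=O)(=O)C(F)(F)F)c1
A3 | alternative 1 | methyl 3-(3,5-dimethoxyphenyl)-3-oxopropanoate | COC(=O)CC(=O)c1cc(OC)cc(OC)c1
A4 | alternative 2 | all-trans 5,7-dihydroxyindane with Cα as tert-butyldimethylsilyl ether and the other six phenols as methyl ethers | COc1ccc([C@H]2c3c(O)cc(O)cc3[C@@H]([C@H](O[Si](C)(C)C(C)(C)C)c3ccc(OC)cc3)[C@@H]2c2cc(OC)cc3c2[C@@H](c2cc(OC)cc(OC)c2)[C@H](c2ccc(OC)cc2)O3)cc1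
A5 | alternative 2 | 2-methyl-6,7-dihydrocyclopenta[b]pyran-4(5H)-one carrying ring A on C5, the dihydrobenzofuranyl group on C6 and the silyloxy(4-methoxyphenyl)methyl group on C7, configured as in A4 | COc1ccc([C@H]2C3=C(OC(C)=CC3=O)[C@@H]([C@H](O[Si](C)(C)C(C)(C)C)c3ccc(OC)cc3)[C@@H]2c2cc(OC)cc3c2[C@@H](c2cc(OC)cc(OC)c2)[C@H](c2ccc(OC)cc2)O3)cc1
A6 | alternative 3 | permethylated target with Cα as a ketone (identical with 33) | COc1ccc([C@H]2c3c(OC)cc(OC)cc3[C@@H](C(=O)c3ccc(OC)cc3)[C@@H]2c2cc(OC)cc3c2[C@@H](c2cc(OC)cc(OC)c2)[C@H](c2ccc(OC)cc2)O3)cc1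
A7 | alternative 3 | indanyl ketone whose ring C carries a free hydroxyl and an ortho (3,5-dimethoxyphenyl)(4-methylbenzenesulfonyl)methyl group | COc1ccc([C@H]2c3c(OC)cc(OC)cc3[C@@H](C(=O)c3ccc(OC)cc3)[C@@H]2c2cc(OC)cc(O)c2C(c2cc(OC)cc(OC)c2)S(=O)(=O)c2ccc(C)cc2)cc1
A8 | alternative 3 | 1-[(4-methoxyphenyl)methyl]thiolan-1-ium bromide | COc1ccc(C[S+]2CCCC2)cc1.[Br-]
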